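**Plan**

- Numbering: tetrahydrofuran ring O1–C2–C3–C4–C5; C3 carries the carbinol carbon C7 (syringyl side), C4 carries the guaiacylmethyl group.
- Enabling feature: C2 is a CH2 flanked by ring O1 and C3, and C3 is α to C7. With C7 as a ketone, C2–C3 is the bond between the aryl ketone enol C3=C7 and the formaldehyde-level oxocarbenium ion O1=C2.
- Cuts, in retrosynthetic order: C7–H (carbinol to ketone); C2–C3 (ring opening to enol silane and O-methoxymethyl ether); C7–aryl (syringyllithium and Weinreb amide); C3–C4 (alkylation of a 3-arylpropanoyl imide with a bromoacetate).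
- Forward: the open chain is joined first (C3–C4, then lactone, amide, acetal, C7–aryl); the single ring closes at C2–C3 in step 10; C7 is then reduced and the phenols are freed.
- Stereochemistry: C4 from the (R)-4-benzyloxazolidinone auxiliary; C3 from C4 during ring closure (trans, also the thermodynamic isomer); C7 from the (R)-oxazaborolidine catalyst.

Key step: step 10

Assumption: the SMILES is read as the trans-(3S,4S) tetrahydrofuran with an (S) carbinol carbon C7, and aryl triisopropylsilyl ethers are taken to survive every step up to the final fluoride treatment.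

**Route**

Step 1
Reactants: 1 3-(4-hydroxy-3-methoxyphenyl)propanoic acid
Product: 3 3-[3-methoxy-4-(triisopropylsilyloxy)phenyl]propanoic acid, via silyl ester 2 (not isolated)
Conditions: i-Pr3SiCl (2.3 equiv), imidazole, DMF, rt; then 1 M HCl, THF, rt
Reagents that add atoms: triisopropylsilyl chloride, CC(C)[Si](Cl)(C(C)C)C(C)C
Why: Phenol protection as a silyl ether, in which both hydroxyls are silylated and the silyl ester, far more labile to aqueous acid than the aryl silyl ether, is then hydrolysed selectively, with no stereocentre involved.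

Step 2
Reactants: 3 3-[3-methoxy-4-(triisopropylsilyloxy)phenyl]propanoic acid; 4 (R)-4-benzyl-1,3-oxazolidin-2-one
Product: 6 (4R)-4-benzyl-3-{3-[3-methoxy-4-(triisopropylsilyloxy)phenyl]propanoyl}-1,3-oxazolidin-2-one, via mixed pivalic anhydride 5 (not isolated)
Conditions: t-BuCOCl, Et3N, THF, −20 °C; then LiCl, 4, −20 °C to rt
Reagents that add atoms: pivaloyl chloride, CC(C)(C)C(=O)Cl (its acyl group is carried by intermediate 5 only and is absent from 6)
Why: Acyl transfer to the oxazolidinone nitrogen through the mixed pivalic anhydride under LiCl and Et3N (N-acylation of an Evans auxiliary) needs no strong base and creates no stereocentre.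

Step 3
Reactants: 6 (4R)-4-benzyl-3-{3-[3-methoxy-4-(triisopropylsilyloxy)phenyl]propanoyl}-1,3-oxazolidin-2-one; 7 tert-butyl bromoacetate
Product: 9 tert-butyl (3S)-4-[(4R)-4-benzyl-2-oxo-1,3-oxazolidin-3-yl]-3-[3-methoxy-4-(triisopropylsilyloxy)benzyl]-4-oxobutanoate, via sodium enolate 8 (not isolated)
Conditions: NaN(SiMe3)2, THF, −78 °C; then 7, −78 to −40 °C
Reagents that add atoms: sodium bis(trimethylsilyl)amide, [Na+].C[Si](C)(C)[N-][Si](C)(C)C (its sodium is held by intermediate 8 only)
Why: Evans asymmetric alkylation, in which the chelated (Z)-sodium enolate is alkylated by the reactive α-bromo ester on the face away from the auxiliary benzyl group, which with the (R)-auxiliary sets the (S) centre that becomes C4 and forms the C3–C4 bond.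

Step 4
Reactants: 9 tert-butyl (3S)-4-[(4R)-4-benzyl-2-oxo-1,3-oxazolidin-3-yl]-3-[3-methoxy-4-(triisopropylsilyloxy)benzyl]-4-oxobutanoate
Product: 11 (4S)-4-[3-methoxy-4-(triisopropylsilyloxy)benzyl]oxolan-2-one, via hydroxy tert-butyl ester 10 (not isolated)
Conditions: LiBH4, MeOH (1 equiv), THF, 0 °C; H2O; then p-toluenesulfonic acid monohydrate (0.1 equiv), toluene, 80 °C
Reagents that add atoms: none
Why: Reductive cleavage of the N-acyloxazolidinone by LiBH4 spares the tert-butyl ester and acid-catalysed loss of isobutene with lactonisation then gives the γ-lactone, the stereocentre being untouched because it is no longer α to a carbonyl group after the reduction.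

Step 5
Reactants: 11 (4S)-4-[3-methoxy-4-(triisopropylsilyloxy)benzyl]oxolan-2-one
Product: 12 (3S)-3-(hydroxymethyl)-N-methoxy-N-methyl-4-[3-methoxy-4-(triisopropylsilyloxy)phenyl]butanamide
Conditions: MeNH(OMe)·HCl, AlMe3, CH2Cl2, 0 °C to rt; aqueous potassium sodium tartrate
Reagents that add atoms: N,O-dimethylhydroxylamine hydrochloride, CNOC.Cl
Why: Weinreb aminolysis of a lactone by the aluminium amide formed from AlMe3 and the amine hydrochloride is a standard ring opening that leaves the β-stereocentre untouched.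

Step 6
Reactants: 12 (3S)-3-(hydroxymethyl)-N-methoxy-N-methyl-4-[3-methoxy-4-(triisopropylsilyloxy)phenyl]butanamide; 13 chloromethyl methyl ether
Product: 14 (3S)-N-methoxy-3-[(methoxymethoxy)methyl]-N-methyl-4-[3-methoxy-4-(triisopropylsilyloxy)phenyl]butanamide
Conditions: 13, i-Pr2NEt, n-Bu4NI (0.1 equiv), CH2Cl2, 0 °C to rt, on crude 12
Reagents that add atoms: none
Why: Alkoxymethylation of the primary alcohol with the chloromethyl ether and a hindered amine (acetal-type O-alkylation) installs the O–CH2–OMe unit whose methylene becomes C2, and immediate use of crude 12 limits relactonisation.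

Step 7
Reactants: 15 4-bromo-2,6-dimethoxyphenol
Product: 16 (4-bromo-2,6-dimethoxyphenoxy)triisopropylsilane
Conditions: i-Pr3SiOSO2CF3, 2,6-lutidine, CH2Cl2, 0 °C to rt
Reagents that add atoms: triisopropylsilyl trifluoromethanesulfonate, CC(C)[Si](OS(=O)(=O)C(F)(F)F)(C(C)C)C(C)C
Why: Silyl ether formation, for which the silyl triflate is chosen because the phenol is flanked by two methoxy groups.

Step 8
Reactants: 16 (4-bromo-2,6-dimethoxyphenoxy)triisopropylsilane; 14 (3S)-N-methoxy-3-[(methoxymethoxy)methyl]-N-methyl-4-[3-methoxy-4-(triisopropylsilyloxy)phenyl]butanamide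
Product: 19 (3S)-1-[3,5-dimethoxy-4-(triisopropylsilyloxy)phenyl]-3-[(methoxymethoxy)methyl]-4-[3-methoxy-4-(triisopropylsilyloxy)phenyl]butan-1-one, via aryllithium 17 (not isolated), via lithium hemiaminal adduct 18 (not isolated)
Conditions: 16 (1.3 equiv), n-BuLi, THF, −78 °C; then 14, −78 to −20 °C; aqueous NH4Cl
Reagents that add atoms: n-butyllithium, [Li]CCCC (its lithium is held by intermediates 17 and 18 only)
Why: Bromine–lithium exchange followed by Weinreb ketone synthesis, in which the chelated tetrahedral adduct persists until the quench so that the aryl ketone forms without over-addition, the acetal and silyl ethers being inert to the aryllithium at low temperature.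

Step 9
Reactants: 19 (3S)-1-[3,5-dimethoxy-4-(triisopropylsilyloxy)phenyl]-3-[(methoxymethoxy)methyl]-4-[3-methoxy-4-(triisopropylsilyloxy)phenyl]butan-1-one
Product: 21 {[(1Z,3S)-1-[3,5-dimethoxy-4-(triisopropylsilyloxy)phenyl]-3-[(methoxymethoxy)methyl]-4-[3-methoxy-4-(triisopropylsilyloxy)phenyl]but-1-en-1-yl]oxy}trimethylsilane, via lithium enolate 20 (not isolated)
Conditions: LiN(SiMe3)2, THF, −78 °C; then Me3SiCl, Et3N, −78 to 0 °C; pentane, cold aqueous NaHCO3
Reagents that add atoms: chlorotrimethylsilane, C[Si](C)(C)Cl; lithium bis(trimethylsilyl)amide, [Li+].C[Si](C)(C)[N-][Si](C)(C)C (its lithium is held by intermediate 20 only)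
Why: Silyl enol ether formation by kinetic deprotonation of the only enolisable position and O-silylation gives the (Z)-enol silane typical of aryl alkyl ketones, and the C4 centre, β to the carbonyl group, is not acidic.

Step 10
Reactants: 21 {[(1Z,3S)-1-[3,5-dimethoxy-4-(triisopropylsilyloxy)phenyl]-3-[(methoxymethoxy)methyl]-4-[3-methoxy-4-(triisopropylsilyloxy)phenyl]but-1-en-1-yl]oxy}trimethylsilane
Product: 23 [(3S,4S)-4-[3-methoxy-4-(triisopropylsilyloxy)benzyl]oxolan-3-yl][3,5-dimethoxy-4-(triisopropylsilyloxy)phenyl]methanone, via oxocarbenium triflate 22 (not isolated)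
Conditions: Me3SiOSO2CF3 (0.3 equiv), 2,6-di-tert-butyl-4-methylpyridine (0.5 equiv), CH2Cl2, −78 to −30 °C; aqueous NaHCO3
Reagents that add atoms: trimethylsilyl trifluoromethanesulfonate, C[Si](C)(C)OS(=O)(=O)C(F)(F)F (its triflate is the counter-ion of intermediate 22 only and nothing of it remains in 23)
Why: Silylation of the more accessible methoxy oxygen of the acetal expels methoxytrimethylsilane and leaves the oxocarbenium ion O1=C2, whose carbon is attacked by the enol silane carbon C3, and loss of the silyl group from the resulting silyloxocarbenium ion returns the aryl ketone and the silyl triflate. This is an intramolecular Mukaiyama-type addition of an enol silane to an alkoxymethyl cation, the known reaction class by which Lewis acids convert alkoxymethyl ethers or aldehyde-derived oxocarbenium ions carrying enol silanes or enol carbamates into 3-acyltetrahydrofurans. The tetrahydrofuran closes in a five-membered mode with the oxocarbenium bond inside the ring and the enol double bond outside it (5-endo for the cation, 5-exo for the enol), a closure that is established for oxocarbenium ions. The new centre C3 is controlled by C4, because with the C4–H bond eclipsing the (Z)-enol to minimise allylic 1,3-strain the tether reaches the enol face opposite the benzyl group, which places aroyl and benzyl trans, and this is also the thermodynamic arrangement to which any cis isomer could be brought with catalytic DBU since C3 is α to the ketone. The step needs ionisation toward the alkoxymethyl cation and carbon attack by the enol in preference to the electron-rich arene, the first secured by the less hindered methoxy oxygen and the second by the far higher nucleophilicity of the enol silane and by five- against seven-membered ring formation, while the hindered pyridine removes triflic acid that would protodesilylate the enol.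

Step 11
Reactants: 23 [(3S,4S)-4-[3-methoxy-4-(triisopropylsilyloxy)benzyl]oxolan-3-yl][3,5-dimethoxy-4-(triisopropylsilyloxy)phenyl]methanone
Product: 24 (S)-[(3S,4S)-4-[3-methoxy-4-(triisopropylsilyloxy)benzyl]oxolan-3-yl][3,5-dimethoxy-4-(triisopropylsilyloxy)phenyl]methanol
Conditions: (3aR)-1-methyl-3,3-diphenyltetrahydro-1H,3H-pyrrolo[1,2-c][1,3,2]oxazaborole (0.5 equiv), BH3·SMe2 (1.0 equiv), THF, −20 °C; MeOH
Reagents that add atoms: none
Why: Corey–Bakshi–Shibata reduction, in which the (R)-oxazaborolidine binds the ketone with the aryl group as the large substituent and delivers hydride to the Re face to give the (S)-carbinol under catalyst control, needed because Felkin–Anh addition anti to C4 alone is expected to favour the C7 epimer.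

Step 12
Reactants: 24 (S)-[(3S,4S)-4-[3-methoxy-4-(triisopropylsilyloxy)benzyl]oxolan-3-yl][3,5-dimethoxy-4-(triisopropylsilyloxy)phenyl]methanol
Product: 25 (S)-[(3S,4S)-4-(4-hydroxy-3-methoxybenzyl)oxolan-3-yl](4-hydroxy-3,5-dimethoxyphenyl)methanol (CNP0307127.2)
Conditions: n-Bu4NF (2.5 equiv), AcOH (2.5 equiv), THF, 0 °C
Reagents that add atoms: none
Why: Fluoride desilylation of the two aryl silyl ethers, buffered with acetic acid so that the phenoxides are protonated at once and the p-hydroxybenzylic carbinol is not exposed to base, leaves all three stereocentres untouched.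

**Compound list**

1 | 3-(4-hydroxy-3-methoxyphenyl)propanoic acid | COc1cc(CCC(=O)O)ccc1O | starting material
2 | triisopropylsilyl 3-[3-methoxy-4-(triisopropylsilyloxy)phenyl]propanoate | COc1cc(CCC(=O)O[Si](C(C)C)(C(C)C)C(C)C)ccc1O[Si](C(C)C)(C(C)C)C(C)C | intermediate (not isolated)
3 | 3-[3-methoxy-4-(triisopropylsilyloxy)phenyl]propanoic acid | COc1cc(CCC(=O)O)ccc1O[Si](C(C)C)(C(C)C)C(C)C | intermediate
4 | (R)-4-benzyl-1,3-oxazolidin-2-one | O=C1N[C@H](Cc2ccccc2)CO1 | starting material
5 | mixed anhydride of 3 with pivalic acid | COc1cc(CCC(=O)OC(=O)C(C)(C)C)ccc1O[Si](C(C)C)(C(C)C)C(C)C | intermediate (not isolated)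
6 | (4R)-4-benzyl-3-{3-[3-methoxy-4-(triisopropylsilyloxy)phenyl]propanoyl}-1,3-oxazolidin-2-one | COc1cc(CCC(=O)N2[C@H](Cc3ccccc3)COC2=O)ccc1O[Si](C(C)C)(C(C)C)C(C)C | intermediate
7 | tert-butyl bromoacetate | CC(C)(C)OC(=O)CBr | starting material
8 | sodium (Z)-enolate of imide 6 (enolate oxygen cis to the arylmethyl group) | COc1cc(C/C=C(\[O-])N2[C@H](Cc3ccccc3)COC2=O)ccc1O[Si](C(C)C)(C(C)C)C(C)C.[Na+] | intermediate (not isolated)
9 | tert-butyl (3S)-4-[(4R)-4-benzyl-2-oxo-1,3-oxazolidin-3-yl]-3-[3-methoxy-4-(triisopropylsilyloxy)benzyl]-4-oxobutanoate | COc1cc(C[C@@H](CC(=O)OC(C)(C)C)C(=O)N2[C@H](Cc3ccccc3)COC2=O)ccc1O[Si](C(C)C)(C(C)C)C(C)C | intermediate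
10 | tert-butyl (3S)-3-(hydroxymethyl)-4-[3-methoxy-4-(triisopropylsilyloxy)phenyl]butanoate | COc1cc(C[C@@H](CC(=O)OC(C)(C)C)CO)ccc1O[Si](C(C)C)(C(C)C)C(C)C | intermediate (not isolated)
11 | (4S)-4-[3-methoxy-4-(triisopropylsilyloxy)benzyl]oxolan-2-one | COc1cc(C[C@@H]2COC(=O)C2)ccc1O[Si](C(C)C)(C(C)C)C(C)C | intermediate
12 | (3S)-3-(hydroxymethyl)-N-methoxy-N-methyl-4-[3-methoxy-4-(triisopropylsilyloxy)phenyl]butanamide | COc1cc(C[C@@H](CC(=O)N(C)OC)CO)ccc1O[Si](C(C)C)(C(C)C)C(C)C | intermediate
13 | chloromethyl methyl ether | COCCl | starting material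
14 | (3S)-N-methoxy-3-[(methoxymethoxy)methyl]-N-methyl-4-[3-methoxy-4-(triisopropylsilyloxy)phenyl]butanamide | COc1cc(C[C@@H](CC(=O)N(C)OC)COCOC)ccc1O[Si](C(C)C)(C(C)C)C(C)C | intermediate
15 | 4-bromo-2,6-dimethoxyphenol | COc1cc(Br)cc(OC)c1O | starting material
16 | (4-bromo-2,6-dimethoxyphenoxy)triisopropylsilane | COc1cc(Br)cc(OC)c1O[Si](C(C)C)(C(C)C)C(C)C | intermediate
17 | [3,5-dimethoxy-4-(triisopropylsilyloxy)phenyl]lithium | [Li]c1cc(OC)c(O[Si](C(C)C)(C(C)C)C(C)C)c(OC)c1 | intermediate (not isolated)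
18 | lithium alkoxide of the tetrahedral adduct of 17 to amide 14 | COc1cc(C[C@@H](CC([O-])(N(C)OC)c2cc(OC)c(O[Si](C(C)C)(C(C)C)C(C)C)c(OC)c2)COCOC)ccc1O[Si](C(C)C)(C(C)C)C(C)C.[Li+] | intermediate (not isolated)
19 | (3S)-1-[3,5-dimethoxy-4-(triisopropylsilyloxy)phenyl]-3-[(methoxymethoxy)methyl]-4-[3-methoxy-4-(triisopropylsilyloxy)phenyl]butan-1-one | COc1cc(C[C@@H](CC(=O)c2cc(OC)c(O[Si](C(C)C)(C(C)C)C(C)C)c(OC)c2)COCOC)ccc1O[Si](C(C)C)(C(C)C)C(C)C | intermediate
20 | lithium (Z)-enolate of ketone 19 | COc1cc(C[C@@H](/C=C(\[O-])c2cc(OC)c(O[Si](C(C)C)(C(C)C)C(C)C)c(OC)c2)COCOC)ccc1O[Si](C(C)C)(C(C)C)C(C)C.[Li+] | intermediate (not isolated)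
21 | (1Z,3S)-trimethylsilyl enol ether of ketone 19 | COc1cc(C[C@@H](/C=C(\O[Si](C)(C)C)c2cc(OC)c(O[Si](C(C)C)(C(C)C)C(C)C)c(OC)c2)COCOC)ccc1O[Si](C(C)C)(C(C)C)C(C)C | intermediate
22 | alkoxymethyl (oxocarbenium) cation from 21 by loss of methoxide, triflate counter-ion | COc1cc(C[C@@H](/C=C(\O[Si](C)(C)C)c2cc(OC)c(O[Si](C(C)C)(C(C)C)C(C)C)c(OC)c2)C[O+]=C)ccc1O[Si](C(C)C)(C(C)C)C(C)C.[O-]S(=O)(=O)C(F)(F)F | intermediate (not isolated)
23 | [(3S,4S)-4-[3-methoxy-4-(triisopropylsilyloxy)benzyl]oxolan-3-yl][3,5-dimethoxy-4-(triisopropylsilyloxy)phenyl]methanone (trans) | COc1cc(C[C@@H]2COC[C@H]2C(=O)c2cc(OC)c(O[Si](C(C)C)(C(C)C)C(C)C)c(OC)c2)ccc1O[Si](C(C)C)(C(C)C)C(C)C | intermediate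
24 | (S)-[(3S,4S)-4-[3-methoxy-4-(triisopropylsilyloxy)benzyl]oxolan-3-yl][3,5-dimethoxy-4-(triisopropylsilyloxy)phenyl]methanol | COc1cc(C[C@@H]2COC[C@H]2[C@H](O)c2cc(OC)c(O[Si](C(C)C)(C(C)C)C(C)C)c(OC)c2)ccc1O[Si](C(C)C)(C(C)C)C(C)C | intermediate
25 | (S)-[(3S,4S)-4-(4-hydroxy-3-methoxybenzyl)oxolan-3-yl](4-hydroxy-3,5-dimethoxyphenyl)methanol, CNP0307127.2 | COc1cc(C[C@@H]2COC[C@H]2[C@H](O)c2cc(OC)c(O)c(OC)c2)ccc1O | target

**Step count and risks**

Total steps: 12. Longest linear sequence: 11 steps (steps 1 to 6 and 8 to 12); step 7 is a one-step branch that joins at step 8.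

Steps most likely to fail:

1. Step 10. The acetal may ionise at the inner oxygen instead, so that the whole alkoxymethyl unit is lost as a methoxymethyl cation and the primary oxygen is merely silylated, or the enol silane may be protodesilylated before the C–C bond forms. The fallback sets out from hydroxy amide 12. The alcohol would be alkylated with (2-methoxyethoxy)methyl chloride and i-Pr2NEt to the (2-methoxyethoxy)methyl ether amide F1. Aryllithium 17 would convert it into the (2-methoxyethoxy)methyl ether ketone F2, and LiN(SiMe3)2 with Me3SiCl into the corresponding enol silane F3. SnCl4 in CH2Cl2 at −78 °C would then ionise the acetal by chelation between the two oxygens of the methoxyethoxy arm, so that only that arm can leave. The same oxocarbenium ion closes to ketone 23, where the route is rejoined.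

2. Step 11. Facial selectivity may be poor, because catalyst control has to override the intrinsic Felkin–Anh bias of the C3 centre. The fallback sets out from ketone 23. Substrate-controlled reduction with LiBH(s-Bu)3 in THF at −78 °C would give the (7R) epimeric carbinol F4. A Mitsunobu reaction with 4-nitrobenzoic acid, PPh3 and diisopropyl azodicarboxylate would invert C7 to the (7S) 4-nitrobenzoate F5. Methanolysis with K2CO3 in MeOH at 0 °C would return carbinol 24.

3. Step 6. Hydroxy amide 12 may relactonise to 11 with loss of the hydroxylamine faster than the primary alcohol is alkoxymethylated. The fallback sets out from lactone 11. Single addition of aryllithium 17 (1.05 equiv, THF, −78 °C) to the lactone carbonyl, followed by a cold quench, would give the γ-hydroxy ketone F6. Alkylation of its primary alcohol with 13 and i-Pr2NEt would give ketone 19 directly, bypassing 12 and 14.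

**Further compounds**

F1 | step 10 | (3S)-N-methoxy-3-{[(2-methoxyethoxy)methoxy]methyl}-N-methyl-4-[3-methoxy-4-(triisopropylsilyloxy)phenyl]butanamide | COc1cc(C[C@@H](CC(=O)N(C)OC)COCOCCOC)ccc1O[Si](C(C)C)(C(C)C)C(C)C
F2 | step 10 | (3S)-1-[3,5-dimethoxy-4-(triisopropylsilyloxy)phenyl]-3-{[(2-methoxyethoxy)methoxy]methyl}-4-[3-methoxy-4-(triisopropylsilyloxy)phenyl]butan-1-one | COc1cc(C[C@@H](CC(=O)c2cc(OC)c(O[Si](C(C)C)(C(C)C)C(C)C)c(OC)c2)COCOCCOC)ccc1O[Si](C(C)C)(C(C)C)C(C)C
F3 | step 10 | (1Z,3S)-trimethylsilyl enol ether of F2 | COc1cc(C[C@@H](/C=C(\O[Si](C)(C)C)c2cc(OC)c(O[Si](C(C)C)(C(C)C)C(C)C)c(OC)c2)COCOCCOC)ccc1O[Si](C(C)C)(C(C)C)C(C)C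
F4 | step 11 | (R)-[(3S,4S)-4-[3-methoxy-4-(triisopropylsilyloxy)benzyl]oxolan-3-yl][3,5-dimethoxy-4-(triisopropylsilyloxy)phenyl]methanol | COc1cc(C[C@@H]2COC[C@H]2[C@@H](O)c2cc(OC)c(O[Si](C(C)C)(C(C)C)C(C)C)c(OC)c2)ccc1O[Si](C(C)C)(C(C)C)C(C)C
F5 | step 11 | (S)-[(3S,4S)-4-[3-methoxy-4-(triisopropylsilyloxy)benzyl]oxolan-3-yl][3,5-dimethoxy-4-(triisopropylsilyloxy)phenyl]methyl 4-nitrobenzoate | COc1cc(C[C@@H]2COC[C@H]2[C@H](OC(=O)c3ccc(cc3)[N+](=O)[O-])c2cc(OC)c(O[Si](C(C)C)(C(C)C)C(C)C)c(OC)c2)ccc1O[Si](C(C)C)(C(C)C)C(C)C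
F6 | step 6 | (3S)-1-[3,5-dimethoxy-4-(triisopropylsilyloxy)phenyl]-3-(hydroxymethyl)-4-[3-methoxy-4-(triisopropylsilyloxy)phenyl]butan-1-one | COc1cc(C[C@@H](CC(=O)c2cc(OC)c(O[Si](C(C)C)(C(C)C)C(C)C)c(OC)c2)CO)ccc1O[Si](C(C)C)(C(C)C)C(C)C
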